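**Strategy**

The quinone ring is read as an oxidised 3-methoxy-1-naphthol, and that naphthol as the electrocyclisation product of an aryl-substituted vinylketene. The ketene is released by photochemical Wolff rearrangement of an acyclic α-methoxy-β-arylacryloyl diazomethane. The methoxy-bearing vinyl carbon (quinone C2) migrates from the acyl carbon to the diazo carbon (C3). The former acyl carbon, now the ketene carbon (C4), then bonds to the only free ortho CH of the benzenoid ring (C4a); the other ortho carbon (C8) carries the 3,4-dimethoxyphenyl group. One operation thus turns an open chain into the second ring, with C2–C3 and C4–C4a both new. Fremy's salt then installs the C1 carbonyl.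

Key step: step 4

Remark: the target has no stereocentre. The only stereochemical element on the way is the enol ether double bond of 5 to 9, drawn as the (Z) isomer expected from the condensation; the key step does not depend on it.

**Route**

Step 1
Reactants: 1 2-bromo-4-methoxybenzaldehyde; 2 (3,4-dimethoxyphenyl)boronic acid
Product: 3 2-(3,4-dimethoxyphenyl)-4-methoxybenzaldehyde
Conditions: Pd(PPh3)4 (cat.), K2CO3, 1,4-dioxane/H2O, 90 °C
Reagents that add atoms: none
Why: Suzuki–Miyaura coupling; the ortho-formyl aryl bromide adds readily to zerovalent palladium and the aldehyde tolerates aqueous carbonate.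

Step 2
Reactants: 3 2-(3,4-dimethoxyphenyl)-4-methoxybenzaldehyde; 4 methyl methoxyacetate
Product: 6 (2Z)-3-[2-(3,4-dimethoxyphenyl)-4-methoxyphenyl]-2-methoxyprop-2-enoic acid, via methyl ester 5 (not isolated)
Conditions: NaOMe (1.5 equiv), MeOH, 0 °C to reflux; then aq NaOH, 60 °C; then aq HCl
Reagents that add atoms: sodium hydroxide, [Na+].[OH-] (oxygen of the acid hydroxyl)
Why: Claisen–Schmidt-type aldol condensation of a non-enolisable aldehyde with the ester enolate, followed by saponification in the same flask, should give the thermodynamically preferred (Z)-α-methoxycinnamic acid (aryl trans to the carboxyl group).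

Step 3
Reactants: 6 (2Z)-3-[2-(3,4-dimethoxyphenyl)-4-methoxyphenyl]-2-methoxyprop-2-enoic acid
Product: 8 (3Z)-1-diazo-4-[2-(3,4-dimethoxyphenyl)-4-methoxyphenyl]-3-methoxybut-3-en-2-one, via acid chloride 7 (not isolated)
Conditions: (COCl)2, DMF (cat.), CH2Cl2, 0 °C to rt, evaporate; then CH2N2 (excess, Et2O), 0 °C
Reagents that add atoms: diazomethane, C=[N+]=[N-]; oxalyl chloride, ClC(=O)C(=O)Cl (supplies only the chlorine of 7)
Why: Acylation of diazomethane by the acid chloride (first stage of an Arndt–Eistert sequence); the trisubstituted, β-aryl, α-methoxy alkene is a poor dipolarophile, so pyrazoline formation should be slow.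

Step 4
Reactants: 8 (3Z)-1-diazo-4-[2-(3,4-dimethoxyphenyl)-4-methoxyphenyl]-3-methoxybut-3-en-2-one
Product: 13 5-(3,4-dimethoxyphenyl)-3,7-dimethoxynaphthalen-1-ol, via (Z)-dienylketene 9 (not isolated), via cyclobutenone 10 (not isolated), via (E)-dienylketene 11 (not isolated), via 8aH-naphthalenone 12 (not isolated)
Conditions: hν (365 nm, or medium-pressure Hg lamp through Pyrex), degassed toluene (0.01 M), rt, argon; then 110 °C
Reagents that add atoms: none
Why: Irradiation expels N2 from 8 and the α-methoxyvinyl group shifts from the acyl carbon to the diazo carbon (photochemical Wolff rearrangement), which creates the bond between the methoxy-bearing carbon and the future quinone CH and leaves ketene 9. In 9 the aryl group lies trans to the ketenyl group, so 9 should close by 4π electrocyclisation to cyclobutenone 10, and heating reopens 10 reversibly until isomer 11, with the aryl group turned inward, is drained by a thermal disrotatory 6π electrocyclisation that forms the six-membered ring between the ketene carbon and the ortho CH of the methoxy-bearing benzene ring. Tautomerisation of 12 restores the arene and gives naphthol 13. The closest known reaction type is the Danheiser benzannulation in its photochemical variant, where an unsaturated diazoketone gives a vinylketene and a 4-aryl-3-alkoxycyclobutenone is converted on heating into a 3-alkoxy-1-naphthol. No stereocentre survives, since the sp3 centres of 10 and 12 are transient and racemic. The step needs the 1,2-shift to win over carbene addition to the arenes, which metal-free photolysis favours, and it needs a single site of ring closure, which is secured because the second ortho position carries the dimethoxyphenyl ring; the alkene geometry of 8 is not critical because 10 connects both ketenes.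

Step 5
Reactants: 13 5-(3,4-dimethoxyphenyl)-3,7-dimethoxynaphthalen-1-ol
Product: 14 8-(3,4-dimethoxyphenyl)-2,6-dimethoxynaphthalene-1,4-dione
Conditions: (KSO3)2NO (Fremy's salt, 2.5 equiv), KH2PO4 buffer, acetone/H2O, 0 °C to rt
Reagents that add atoms: potassium nitrosodisulfonate (Fremy's salt), [K+].[K+].[O]N(S(=O)(=O)[O-])S(=O)(=O)[O-]
Why: Teuber oxidation; the naphthoxyl radical should couple with a second nitrosodisulfonate radical at the free para carbon, which the adjacent methoxy group also activates, and loss of imidodisulfonate gives the para-quinone while the methyl ethers and the veratryl ring stay untouched.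

**Compound list**

1 | 2-bromo-4-methoxybenzaldehyde | COc1ccc(C=O)c(Br)c1 | starting material
2 | (3,4-dimethoxyphenyl)boronic acid | COc1ccc(B(O)O)cc1OC | starting material
3 | 2-(3,4-dimethoxyphenyl)-4-methoxybenzaldehyde | COc1ccc(C=O)c(-c2ccc(OC)c(OC)c2)c1 | intermediate
4 | methyl methoxyacetate | COCC(=O)OC | starting material
5 | methyl (2Z)-3-[2-(3,4-dimethoxyphenyl)-4-methoxyphenyl]-2-methoxyprop-2-enoate | COc1ccc(/C=C(\OC)C(=O)OC)c(-c2ccc(OC)c(OC)c2)c1 | intermediate
6 | (2Z)-3-[2-(3,4-dimethoxyphenyl)-4-methoxyphenyl]-2-methoxyprop-2-enoic acid | COc1ccc(/C=C(\OC)C(O)=O)c(-c2ccc(OC)c(OC)c2)c1 | intermediate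
7 | (2Z)-3-[2-(3,4-dimethoxyphenyl)-4-methoxyphenyl]-2-methoxyprop-2-enoyl chloride | COc1ccc(/C=C(\OC)C(Cl)=O)c(-c2ccc(OC)c(OC)c2)c1 | intermediate
8 | (3Z)-1-diazo-4-[2-(3,4-dimethoxyphenyl)-4-methoxyphenyl]-3-methoxybut-3-en-2-one | COc1ccc(/C=C(\OC)C(=O)C=[N+]=[N-])c(-c2ccc(OC)c(OC)c2)c1 | intermediate
9 | (3Z)-4-[2-(3,4-dimethoxyphenyl)-4-methoxyphenyl]-3-methoxybuta-1,3-dien-1-one | COc1ccc(/C=C(\OC)C=C=O)c(-c2ccc(OC)c(OC)c2)c1 | intermediate
10 | 4-[2-(3,4-dimethoxyphenyl)-4-methoxyphenyl]-3-methoxycyclobut-2-en-1-one (racemic) | COC1=CC(=O)C1c1ccc(OC)cc1-c1ccc(OC)c(OC)c1 | intermediate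
11 | (3E)-4-[2-(3,4-dimethoxyphenyl)-4-methoxyphenyl]-3-methoxybuta-1,3-dien-1-one | COc1ccc(/C=C(/OC)C=C=O)c(-c2ccc(OC)c(OC)c2)c1 | intermediate
12 | 5-(3,4-dimethoxyphenyl)-3,7-dimethoxy-8aH-naphthalen-1-one (racemic) | COC1=CC(=O)C2C=C(OC)C=C(c3ccc(OC)c(OC)c3)C2=C1 | intermediate
13 | 5-(3,4-dimethoxyphenyl)-3,7-dimethoxynaphthalen-1-ol | COc1cc(O)c2cc(OC)cc(-c3ccc(OC)c(OC)c3)c2c1 | intermediate
14 | 8-(3,4-dimethoxyphenyl)-2,6-dimethoxynaphthalene-1,4-dione | COC1=CC(=O)c2cc(OC)cc(-c3ccc(OC)c(OC)c3)c2C1=O | target

**Step count and risks**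

Total step count: 5. Longest linear sequence: 5 steps (1 to 14).

Steps most likely to fail:

Step 4. After loss of N2 the carbene may add to one of the arene rings instead of rearranging, and the ketene, with no trap present, may dimerise before the slow inward rotation of the aryl group lets it cyclise. The fallback sets out from 8 and separates the two events. Wolff rearrangement in the presence of water (PhCO2Ag cat., Et3N, dioxane/H2O; Arndt–Eistert homologation) should trap the ketene at once as (3Z)-4-[2-(3,4-dimethoxyphenyl)-4-methoxyphenyl]-3-methoxybut-3-enoic acid F1. Heating F1 with Ac2O and NaOAc, the cyclodehydration that is standard for 4-arylbut-3-enoic acids and under which the double bond can equilibrate through the conjugated isomer, should close the ring to 5-(3,4-dimethoxyphenyl)-3,7-dimethoxynaphthalen-1-yl acetate F2. Methanolysis (K2CO3, MeOH) then comes back to the route at 13.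

Step 5. The radical coupling may take place at the ortho carbon between the hydroxyl and methoxy groups instead of the para carbon, which is crowded by the peri aryl group, and would then lead to a 1,2-quinone. The fallback sets out from 13 and uses sensitised photooxygenation (O2, tetraphenylporphyrin cat., visible light, CH2Cl2). Singlet oxygen adds across the 1,4-positions of the phenolic ring, so only the para position can be oxygenated. This should give 5-(3,4-dimethoxyphenyl)-4-hydroperoxy-3,7-dimethoxynaphthalen-1(4H)-one F3, which loses water (Et3N or on silica) and comes back to the route at 14.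

Step 3. Diazomethane may undergo dipolar cycloaddition to the acrylate double bond, or the diazoketone may capture HCl to give a chloromethyl ketone. The fallback sets out from 6 and avoids acylation of diazomethane. MeLi (2.2 equiv, THF, −78 to 0 °C) should give (3Z)-4-[2-(3,4-dimethoxyphenyl)-4-methoxyphenyl]-3-methoxybut-3-en-2-one F4. Its lithium enolate (LiN(SiMe3)2, THF, −78 °C) is acylated with CF3CO2CH2CF3 to (5Z)-6-[2-(3,4-dimethoxyphenyl)-4-methoxyphenyl]-1,1,1-trifluoro-5-methoxyhex-5-ene-2,4-dione F5. Detrifluoroacetylative diazo transfer (CH3SO2N3, Et3N, H2O, MeCN, rt) then comes back to the route at 8.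

**Further compounds**

F1 | step 4 | (3Z)-4-[2-(3,4-dimethoxyphenyl)-4-methoxyphenyl]-3-methoxybut-3-enoic acid | COc1ccc(/C=C(\OC)CC(O)=O)c(-c2ccc(OC)c(OC)c2)c1
F2 | step 4 | 5-(3,4-dimethoxyphenyl)-3,7-dimethoxynaphthalen-1-yl acetate | COc1cc(OC(C)=O)c2cc(OC)cc(-c3ccc(OC)c(OC)c3)c2c1
F3 | step 5 | 5-(3,4-dimethoxyphenyl)-4-hydroperoxy-3,7-dimethoxynaphthalen-1(4H)-one (racemic) | COC1=CC(=O)c2cc(OC)cc(-c3ccc(OC)c(OC)c3)c2C1OO
F4 | step 3 | (3Z)-4-[2-(3,4-dimethoxyphenyl)-4-methoxyphenyl]-3-methoxybut-3-en-2-one | COc1ccc(/C=C(\OC)C(C)=O)c(-c2ccc(OC)c(OC)c2)c1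
F5 | step 3 | (5Z)-6-[2-(3,4-dimethoxyphenyl)-4-methoxyphenyl]-1,1,1-trifluoro-5-methoxyhex-5-ene-2,4-dione | COc1ccc(/C=C(\OC)C(=O)CC(=O)C(F)(F)F)c(-c2ccc(OC)c(OC)c2)c1
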